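**Strategy.** The synthesis rests on reading ring B (C5–C6–C7–C8–C9–C10) as a Diels–Alder cyclohexene: the ring-fusion bond C5–C10 and the bond C8–C9 lie 1,4 across it, and the C7=C8 olefin is the one-position isomer of a cycloadduct C6=C7 olefin. An intramolecular [4+2] cycloaddition of an acyclic (2E,8E,10E)-trienoate, whose C1–C4 tether carries the C3 carbinol and the C4 gem-dimethyl group, closes rings A and B in one operation and sets C5, C9 and C10 from the alkene geometries, an endo transition state and the equatorial C3 oxygen. Ester reduction, olefin migration, aryl ether formation and acetylation complete the target.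

Key step: step 4

Remark: drimane numbering is used for the bicyclic compounds (decalin C1–C10, C11 on C9, C12 on C8, C13/C14 on C4, C15 on C10); the target is (3R,5S,9R,10R).

Step 1
Reactants: 1 methyl (2E)-3,7-dimethylocta-2,6-dienoate (methyl geranate)
Product: 3 methyl (2E)-3-methyl-6-oxohex-2-enoate, via ozonide 2 (not isolated)
Conditions: O3 (1.0 equiv), CH2Cl2, −78 °C; then Me2S, −78 °C → rt
Reagents that add atoms: ozone, [O-][O+]=O
Why: Chemoselective ozonolysis; ozone should attack the electron-rich trisubstituted 6,7-alkene much faster than the ester-conjugated 2,3-alkene, and reductive cleavage of the ozonide gives the aldehyde.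

Step 2
Reactants: 3 methyl (2E)-3-methyl-6-oxohex-2-enoate; 4 prenylmagnesium chloride; 5 (−)-B-methoxydiisopinocampheylborane (from (+)-α-pinene)
Product: 8 methyl (2E,6R)-6-hydroxy-3,7,7-trimethylnona-2,8-dienoate, via B-prenyldiisopinocampheylborane 6 (not isolated), via borinate ester 7 (not isolated)
Conditions: 4 + 5, Et2O/THF, −78 °C → rt; then 3, −78 °C; then NaBO3·4H2O, THF/H2O, rt
Reagents that add atoms: none
Why: Brown asymmetric reverse prenylation; the allylborane adds through its γ-carbon in a chair six-membered transition state, which creates the C(CH3)2 quaternary carbon and the carbinol centre, and the (+)-α-pinene-derived Ipc groups direct attack to the Si face of the aldehyde (6R here), while the enoate is inert at −78 °C.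

Step 3
Reactants: 8 methyl (2E,6R)-6-hydroxy-3,7,7-trimethylnona-2,8-dienoate; 9 (E)-1-bromoprop-1-ene
Product: 10 methyl (2E,6R,8E,10E)-6-hydroxy-3,7,7-trimethyldodeca-2,8,10-trienoate
Conditions: Pd(OAc)2 (5 mol %), P(o-tol)3 (10 mol %), Et3N, MeCN, 80 °C, sealed tube
Reagents that add atoms: none
Why: Mizoroki–Heck vinylation of the terminal alkene; the vinylpalladium species adds to the unhindered CH2 terminus, the neopentyl position offers no allylic hydrogen for side reactions, and syn β-hydride elimination should give the E,E-diene with retention of the bromide geometry.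

Step 4
Reactants: 10 methyl (2E,6R,8E,10E)-6-hydroxy-3,7,7-trimethyldodeca-2,8,10-trienoate
Product: 11 methyl (3R,5S,8R,9R,10R)-3-hydroxydrim-6-en-11-oate (trans-fused; 5-H, 8-H and 9-H on one face, the C8, C10 methyls, the ester and 3-OH on the other)
Conditions: toluene (0.01 M), BHT (cat.), 185 °C, sealed tube
Reagents that add atoms: none
Why: A thermal type-1 intramolecular Diels–Alder reaction (concerted suprafacial [4π+2π]) between the (8E,10E)-diene and the ester-activated (2E)-alkene forms C5–C10 and C8–C9 together. Ring B closes as the cycloaddition ring and ring A as the six-membered ring spanned by the four-carbon tether C1–C4, both in the fused mode. The E geometry of the dienophile places the C10 methyl and the C9 ester cis, the E,E-diene places the C8 methyl cis to them, and the endo transition state (ester under the diene, tether anti) gives the trans ring fusion with 5-H anti to the C10 methyl. The absolute sense is relayed from C3, because the chair-like tether with the C3 hydroxyl equatorial next to the gem-dimethyl group exposes one diene face. The step needs endo and π-facial selectivity; the terminal E ester, the Thorpe–Ingold effect of C4 and the C3 stereocentre should favour 11, and minor isomers would be removed by chromatography.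

Step 5
Reactants: 11 methyl (3R,5S,8R,9R,10R)-3-hydroxydrim-6-en-11-oate
Product: 12 (3R,5S,8R,9R,10R)-drim-6-ene-3,11-diol
Conditions: LiAlH4, THF, 0 °C → rt; Fieser work-up
Reagents that add atoms: none
Why: Hydride reduction of the hindered ester to the primary alcohol; the isolated alkene and all stereocentres are untouched because no enolisation occurs.

Step 6
Reactants: 12 (3R,5S,8R,9R,10R)-drim-6-ene-3,11-diol
Product: 13 (3R,5S,9R,10R)-drim-7-ene-3,11-diol
Conditions: RhCl3·3H2O (5 mol %), EtOH, 70 °C, stopped at full conversion of 12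
Reagents that add atoms: none
Why: Metal-hydride-catalysed olefin migration (insertion/β-hydride elimination); Rh–H should add from the face anti to the angular methyl with the metal at C7 (C6 is shielded by the 4,4-dimethyl group) and syn elimination of 8-H gives the trisubstituted 7,8-alkene, which re-inserts only slowly, and since C8 becomes sp2 any C8 epimer converges on 13.

Step 7
Reactants: 13 (3R,5S,9R,10R)-drim-7-ene-3,11-diol; 14 umbelliferone (7-hydroxy-2H-chromen-2-one)
Product: 15 7-{[(3R,5S,9R,10R)-3-hydroxydrim-7-en-11-yl]oxy}-2H-chromen-2-one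
Conditions: PPh3, DIAD, THF, 0 °C → rt
Reagents that add atoms: none
Why: Mitsunobu etherification; the acidic phenol is O-alkylated by the primary alkoxyphosphonium ion, while the secondary 3-OH next to the gem-dimethyl group is too hindered to be activated.

Step 8
Reactants: 15 7-{[(3R,5S,9R,10R)-3-hydroxydrim-7-en-11-yl]oxy}-2H-chromen-2-one
Product: 16 (3R,5S,9R,10R)-11-[(2-oxo-2H-chromen-7-yl)oxy]drim-7-en-3-yl acetate (CNP0224712.1)
Conditions: Ac2O, pyridine, DMAP (cat.), CH2Cl2, rt
Reagents that add atoms: acetic anhydride, CC(=O)OC(C)=O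
Why: DMAP-catalysed acylation of the equatorial secondary alcohol; the aryl ether, the lactone and the alkene are inert.

**Compound list**

1 | methyl (2E)-3,7-dimethylocta-2,6-dienoate (methyl geranate) | COC(=O)/C=C(\C)CCC=C(C)C | starting material
2 | methyl (2E)-5-(5,5-dimethyl-1,2,4-trioxolan-3-yl)-3-methylpent-2-enoate (ozonide) | COC(=O)/C=C(\C)CCC1OOC(C)(C)O1 | intermediate
3 | methyl (2E)-3-methyl-6-oxohex-2-enoate | COC(=O)/C=C(\C)CCC=O | intermediate
4 | prenylmagnesium chloride | CC(C)=CC[Mg]Cl | starting material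
5 | (−)-B-methoxydiisopinocampheylborane | COB([C@@H]1C[C@@H]2C[C@H]([C@H]1C)C2(C)C)[C@@H]1C[C@@H]2C[C@H]([C@H]1C)C2(C)C | starting material
6 | B-prenyldiisopinocampheylborane | CC(C)=CCB([C@@H]1C[C@@H]2C[C@H]([C@H]1C)C2(C)C)[C@@H]1C[C@@H]2C[C@H]([C@H]1C)C2(C)C | intermediate
7 | diisopinocampheylborinate ester of 8 | COC(=O)/C=C(\C)CC[C@@H](OB([C@@H]1C[C@@H]2C[C@H]([C@H]1C)C2(C)C)[C@@H]1C[C@@H]2C[C@H]([C@H]1C)C2(C)C)C(C)(C)C=C | intermediate
8 | methyl (2E,6R)-6-hydroxy-3,7,7-trimethylnona-2,8-dienoate | COC(=O)/C=C(\C)CC[C@@H](O)C(C)(C)C=C | intermediate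
9 | (E)-1-bromoprop-1-ene | C/C=C/Br | starting material
10 | methyl (2E,6R,8E,10E)-6-hydroxy-3,7,7-trimethyldodeca-2,8,10-trienoate | COC(=O)/C=C(\C)CC[C@@H](O)C(C)(C)/C=C/C=C/C | intermediate
11 | methyl (3R,5S,8R,9R,10R)-3-hydroxydrim-6-en-11-oate | O[C@@H]1CC[C@@]2(C)[C@H](C(=O)OC)[C@H](C)C=C[C@@H]2C1(C)C | intermediate
12 | (3R,5S,8R,9R,10R)-drim-6-ene-3,11-diol | O[C@@H]1CC[C@@]2(C)[C@H](CO)[C@H](C)C=C[C@@H]2C1(C)C | intermediate
13 | (3R,5S,9R,10R)-drim-7-ene-3,11-diol | O[C@@H]1CC[C@@]2(C)[C@H](CO)C(C)=CC[C@@H]2C1(C)C | intermediate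
14 | umbelliferone (7-hydroxy-2H-chromen-2-one) | Oc1ccc2ccc(=O)oc2c1 | starting material
15 | 7-{[(3R,5S,9R,10R)-3-hydroxydrim-7-en-11-yl]oxy}-2H-chromen-2-one | O[C@@H]1CC[C@@]2(C)[C@H](COc3ccc4ccc(=O)oc4c3)C(C)=CC[C@@H]2C1(C)C | intermediate
16 | (3R,5S,9R,10R)-11-[(2-oxo-2H-chromen-7-yl)oxy]drim-7-en-3-yl acetate | CC(=O)O[C@@H]1CC[C@@]2(C)[C@H](COc3ccc4ccc(=O)oc4c3)C(C)=CC[C@@H]2C1(C)C | target

**Step count.** Total: 8 steps. Longest linear sequence: 8 steps, from 1.

**Steps most likely to fail**

1. Step 4 (key cycloaddition). The β,β-disubstituted ester dienophile may react sluggishly, and under purely thermal conditions the exo transition state or the other diene face may compete, giving cis-fused or C3-mismatched adducts. The fallback sets out from 10 and changes the dienophile to an enal that cyclises under Lewis acid promotion at low temperature. DIBAL-H (CH2Cl2, −78 °C) should reduce the ester to the allylic diol (2E,6R,8E,10E)-3,7,7-trimethyldodeca-2,8,10-triene-1,6-diol F1. MnO2 (CH2Cl2, rt) should oxidise only the allylic alcohol to the enal (2E,6R,8E,10E)-6-hydroxy-3,7,7-trimethyldodeca-2,8,10-trienal F2. Me2AlCl (2.2 equiv, CH2Cl2, −40 → 0 °C) should then give, through a strongly endo-selective cycloaddition, the aldehyde (3R,5S,8R,9R,10R)-3-hydroxydrim-6-en-11-al F3. NaBH4 (MeOH, 0 °C) returns to the route at 12.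

2. Step 6 (olefin migration). The migration may run on to the tetrasubstituted 8,9-position, or it may proceed toward C5, because only steric factors distinguish the two allylic hydrogens. The fallback sets out from 12 and replaces catalysis by a stoichiometric, regiodefined sequence.
   - TBSOTf/2,6-lutidine should give the bis-silyl ether (3R,5S,8R,9R,10R)-3,11-bis(tert-butyldimethylsilyloxy)drim-6-ene F4.
   - Hydroboration–oxidation (BH3·THF; NaOH, H2O2) should place boron at the less hindered C7, anti to the angular methyl, and give the 7-ol 3,11-bis(tert-butyldimethylsilyloxy)drimane-7-ol F5.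
   - Dess–Martin periodinane should give the ketone 3,11-bis(tert-butyldimethylsilyloxy)drimane-7-one F6.
   - Tf2O with 2,6-di-tert-butyl-4-methylpyridine should give the thermodynamic, more substituted enol triflate 3,11-bis(tert-butyldimethylsilyloxy)drim-7-en-7-yl trifluoromethanesulfonate F7.
   - Pd(OAc)2/PPh3, Bu3N, HCO2H (DMF, 60 °C) should reduce it to (3R,5S,9R,10R)-3,11-bis(tert-butyldimethylsilyloxy)drim-7-ene F8.
   - TBAF (THF) returns to the route at 13.

3. Step 7 (Mitsunobu etherification). Substitution at the β-branched primary carbon next to the quaternary C10 may be slow, so that elimination of the activated alcohol or alkylation of the hydrazide competes. The fallback sets out from 13 and forms the aryl–oxygen bond instead of the alkyl–oxygen bond: Pd-catalysed C–O coupling with 7-bromocoumarin (Pd2(dba)3, RockPhos, Cs2CO3, toluene, 90 °C), in which the primary alcohol should react in preference to the hindered secondary one, gives 15 directly and returns to the route there.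

**Further compounds**

F1 | step 4 | (2E,6R,8E,10E)-3,7,7-trimethyldodeca-2,8,10-triene-1,6-diol | OC/C=C(\C)CC[C@@H](O)C(C)(C)/C=C/C=C/C
F2 | step 4 | (2E,6R,8E,10E)-6-hydroxy-3,7,7-trimethyldodeca-2,8,10-trienal | O=C/C=C(\C)CC[C@@H](O)C(C)(C)/C=C/C=C/C
F3 | step 4 | (3R,5S,8R,9R,10R)-3-hydroxydrim-6-en-11-al | O[C@@H]1CC[C@@]2(C)[C@H](C=O)[C@H](C)C=C[C@@H]2C1(C)C
F4 | step 6 | (3R,5S,8R,9R,10R)-3,11-bis(tert-butyldimethylsilyloxy)drim-6-ene | CC(C)(C)[Si](C)(C)O[C@@H]1CC[C@@]2(C)[C@H](CO[Si](C)(C)C(C)(C)C)[C@H](C)C=C[C@@H]2C1(C)C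
F5 | step 6 | 3,11-bis(tert-butyldimethylsilyloxy)drimane-7-ol (7-OH anti to C15) | CC(C)(C)[Si](C)(C)O[C@@H]1CC[C@@]2(C)[C@H](CO[Si](C)(C)C(C)(C)C)[C@H](C)[C@@H](O)C[C@@H]2C1(C)C
F6 | step 6 | 3,11-bis(tert-butyldimethylsilyloxy)drimane-7-one | CC(C)(C)[Si](C)(C)O[C@@H]1CC[C@@]2(C)[C@H](CO[Si](C)(C)C(C)(C)C)[C@H](C)C(=O)C[C@@H]2C1(C)C
F7 | step 6 | 3,11-bis(tert-butyldimethylsilyloxy)drim-7-en-7-yl trifluoromethanesulfonate | CC(C)(C)[Si](C)(C)O[C@@H]1CC[C@@]2(C)[C@H](CO[Si](C)(C)C(C)(C)C)C(C)=C(OS(=O)(=O)C(F)(F)F)C[C@@H]2C1(C)C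
F8 | step 6 | (3R,5S,9R,10R)-3,11-bis(tert-butyldimethylsilyloxy)drim-7-ene | CC(C)(C)[Si](C)(C)O[C@@H]1CC[C@@]2(C)[C@H](CO[Si](C)(C)C(C)(C)C)C(C)=CC[C@@H]2C1(C)C
F0 | step 7 | none | none
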